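**Retrosynthetic overview**
1. Target 32 ⇐ 28 by PMB removal, C19 oxidation and ester hydrolysis. Ring 2 (the oxolane), C3, C4 and the C18 carboxyl carbon all come from one palladium-catalysed alkoxycarbonylation of the macrocyclic E-alkenol 27 (no aldol, no oxa-Michael).
2. Ring 1 (the 14-membered carbocycle, formed first) ⇐ intramolecular B-alkyl Suzuki–Miyaura coupling at C10–C11 of iodoalkene 23 (no ring-closing metathesis). The Z-C11=C12 geometry is pre-set by propyne carbocupration.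
3. C1 and the E-C3=C4 alkene ⇐ Ireland–Claisen rearrangement of allylic ester 19. The C4 carbinol centre is sacrificed to set C1, and C3/C4 are then rebuilt relative to C1 (line 1).
4. 19 ⇐ dienol 8 + iodo acid 17. C8 comes from a copper-catalysed asymmetric allylic alkylation, the C4 carbinol from a catalytic asymmetric vinylzinc addition.
5. Starting materials: (E)-1,4-dibromobut-2-ene, 4-methoxybenzyl alcohol, 2-(3-bromopropyl)-1,3-dioxolane, (4-bromobutoxy)(tert-butyl)dimethylsilane, propyne.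

Assumption and convention (one line): the SMILES defines the absolute configuration, which is (1R,3R,4S,8R,11Z) in cembrane numbering (C1 = CH bearing CMe2O, C3 = OCH, C4 and C8 = CH–CO2H carrying C18 and C19, C11=C12 alkene, C15 = CMe2); these atom labels are used below.

**Route**

Step 1
Reactants: 1 (E)-1,4-dibromobut-2-ene; 2 4-methoxybenzyl alcohol
Product: 3 (E)-1-bromo-4-[(4-methoxybenzyl)oxy]but-2-ene
Conditions: NaH, THF, 0 °C → rt (1 in threefold excess)
Reagents that add atoms: none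
Why: Williamson ether synthesis in which the alkoxide of 2 displaces one allylic bromide of 1 by SN2, the excess of 1 suppresses double substitution, and the E-alkene is untouched (no stereocentre formed).

Step 2
Reactants: 3 (E)-1-bromo-4-[(4-methoxybenzyl)oxy]but-2-ene; 4 2-(3-bromopropyl)-1,3-dioxolane
Product: 6 2-[(4R)-4-{[(4-methoxybenzyl)oxy]methyl}hex-5-en-1-yl]-1,3-dioxolane, via alkylmagnesium bromide 5 (not isolated)
Conditions: 4, Mg, Et2O; then 3, CuBr·SMe2 (5 mol %), Taniaphos (C43H39FeNP2, 6 mol %, enantiomer giving (R)-6), CH2Cl2, −75 °C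
Reagents that add atoms: none
Why: Copper-catalysed asymmetric allylic alkylation (SN2' substitution by a Grignard reagent under a chiral ferrocenyl diphosphine) delivers the alkyl group of 5 to the γ-carbon on the ligand-selected alkene face, giving the branched product and setting C8 as R.

Step 3
Reactants: 6 2-[(4R)-4-{[(4-methoxybenzyl)oxy]methyl}hex-5-en-1-yl]-1,3-dioxolane
Product: 7 (5R)-5-{[(4-methoxybenzyl)oxy]methyl}hept-6-enal
Conditions: dilute aq. HCl, THF, rt
Reagents that add atoms: water, O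
Why: Acid-catalysed acetal hydrolysis frees the C4 aldehyde, while the PMB ether, the terminal alkene and C8 are inert to dilute aqueous acid.

Step 4
Reactants: 7 (5R)-5-{[(4-methoxybenzyl)oxy]methyl}hept-6-enal
Product: 8 (3S,7R)-7-{[(4-methoxybenzyl)oxy]methyl}nona-1,8-dien-3-ol
Conditions: Zn(CH=CH2)2 (2 equiv), (+)-MIB (3-exo-morpholinoisoborneol, 10 mol %; antipode chosen for Re-face attack), toluene/hexane, −20 → 0 °C; dilute aq. HCl quench
Reagents that add atoms: divinylzinc, C=C[Zn]C=C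
Why: Amino-alcohol-catalysed enantioselective 1,2-addition of a vinylzinc reagent to an aldehyde, in which the chiral zinc aminoalkoxide directs vinyl to the Re face and sets the C4 carbinol as S independently of the remote C8 centre.

Step 5
Reactants: 9 (4-bromobutoxy)(tert-butyl)dimethylsilane; 10 propyne
Product: 14 tert-butyl{[(5Z)-6-iodo-5-methylhex-5-en-1-yl]oxy}dimethylsilane, via alkylmagnesium bromide 11 (not isolated), via alkylcopper 12 (not isolated), via alkenylcopper 13 (not isolated)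
Conditions: Mg, Et2O; CuBr·SMe2 (1 equiv), Et2O/Me2S, −45 °C; propyne, −25 °C; I2, −78 → 0 °C
Reagents that add atoms: iodine, [I][I]
Why: Normant carbocupration, in which the alkylcopper adds syn across propyne with the alkyl group on the internal carbon and iodinolysis of the alkenyl–copper bond with retention gives the Z-iodoalkene (chain cis to iodine), fixing the future C11=C12 geometry.

Step 6
Reactants: 14 tert-butyl{[(5Z)-6-iodo-5-methylhex-5-en-1-yl]oxy}dimethylsilane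
Product: 17 (5Z)-6-iodo-5-methylhex-5-enoic acid, via iodo alcohol 15 (not isolated), via iodo aldehyde 16 (not isolated)
Conditions: CrO3, H2SO4, acetone/H2O, 0 °C → rt
Reagents that add atoms: water, O
Why: Jones oxidation, in which the aqueous acid cleaves the primary silyl ether and chromic acid oxidises the alcohol through the aldehyde hydrate to the acid, the electron-poor iodoalkene being inert.

Step 7
Reactants: 8 (3S,7R)-7-{[(4-methoxybenzyl)oxy]methyl}nona-1,8-dien-3-ol; 17 (5Z)-6-iodo-5-methylhex-5-enoic acid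
Product: 19 (3S,7R)-7-{[(4-methoxybenzyl)oxy]methyl}nona-1,8-dien-3-yl (5Z)-6-iodo-5-methylhex-5-enoate, via O-acylisourea 18 (not isolated)
Conditions: N,N'-dicyclohexylcarbodiimide, DMAP (cat.), CH2Cl2, 0 °C → rt
Reagents that add atoms: none
Why: Steglich esterification, in which the carbodiimide activates 17 as an O-acylisourea that acylates the secondary allylic alcohol at oxygen, so the C4 configuration is retained.

Step 8
Reactants: 19 (3S,7R)-7-{[(4-methoxybenzyl)oxy]methyl}nona-1,8-dien-3-yl (5Z)-6-iodo-5-methylhex-5-enoate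
Product: 22 (2R,4E,9R)-2-[(3Z)-4-iodo-3-methylbut-3-en-1-yl]-9-{[(4-methoxybenzyl)oxy]methyl}undeca-4,10-dienoic acid, via silyl ketene acetal 20 (not isolated), via trimethylsilyl ester 21 (not isolated)
Conditions: LiN(i-Pr)2, THF, −78 °C; Me3SiCl; −78 → 50 °C; dilute aq. HCl
Reagents that add atoms: none
Why: Ireland–Claisen rearrangement, in which kinetic enolisation in THF gives the ketene acetal with the C14 chain cis to the allylic oxygen and the chair transition state with the C5 chain equatorial forms the C1–C2 bond and the E-C3=C4 alkene and transfers the S-carbinol chirality to C1 (R).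

Step 9
Reactants: 22 (2R,4E,9R)-2-[(3Z)-4-iodo-3-methylbut-3-en-1-yl]-9-{[(4-methoxybenzyl)oxy]methyl}undeca-4,10-dienoic acid
Product: 23 methyl (2R,4E,9R)-2-[(3Z)-4-iodo-3-methylbut-3-en-1-yl]-9-{[(4-methoxybenzyl)oxy]methyl}undeca-4,10-dienoate
Conditions: MeI, K2CO3, DMF, rt
Reagents that add atoms: iodomethane, [CH3]I
Why: SN2 O-methylation of the potassium carboxylate, with carbonate too weak a base to epimerise the C1 α-centre.

Step 10
Reactants: 23 methyl (2R,4E,9R)-2-[(3Z)-4-iodo-3-methylbut-3-en-1-yl]-9-{[(4-methoxybenzyl)oxy]methyl}undeca-4,10-dienoate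
Product: 25 methyl (1R,3E,8R,11Z)-8-{[(4-methoxybenzyl)oxy]methyl}-12-methylcyclotetradeca-3,11-diene-1-carboxylate, via B-alkyl-9-BBN adduct 24 (not isolated)
Conditions: 9-BBN, THF, rt; then slow addition to Pd(dppf)Cl2 (15 mol %), AsPh3, Cs2CO3, DMF/THF/H2O, rt → 45 °C, 2 mmol/L
Reagents that add atoms: none
Why: Hydroboration followed by intramolecular B-alkyl Suzuki–Miyaura macrocyclisation, in which 9-BBN adds anti-Markovnikov only to the single terminal alkene and oxidative addition of zerovalent palladium to the iodoalkene, transmetalation and reductive elimination close ring 1 at C10–C11 with retention of the Z geometry.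

Step 11
Reactants: 25 methyl (1R,3E,8R,11Z)-8-{[(4-methoxybenzyl)oxy]methyl}-12-methylcyclotetradeca-3,11-diene-1-carboxylate
Product: 27 2-[(1R,3E,8R,11Z)-8-{[(4-methoxybenzyl)oxy]methyl}-12-methylcyclotetradeca-3,11-dien-1-yl]propan-2-ol, via methyl ketone 26 (not isolated)
Conditions: MeMgBr (4 equiv), THF, −20 → 0 °C; dilute aq. HCl quench
Reagents that add atoms: methylmagnesium bromide, C[Mg]Br
Why: Double Grignard addition to the ester through the methyl ketone builds the tertiary carbinol C15, and addition outpaces enolisation at low temperature so C1 is retained.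

Step 12
Reactants: 27 2-[(1R,3E,8R,11Z)-8-{[(4-methoxybenzyl)oxy]methyl}-12-methylcyclotetradeca-3,11-dien-1-yl]propan-2-ol
Product: 28 methyl (1R,4Z,8R,12S,13R)-8-{[(4-methoxybenzyl)oxy]methyl}-4,15,15-trimethyl-14-oxabicyclo[11.2.1]hexadec-4-ene-12-carboxylate
Conditions: PdCl2 (10 mol %), CuCl2 (3 equiv), NaOAc (3 equiv), CO (1 atm), MeOH, rt
Reagents that add atoms: carbon monoxide, [C-]#[O+]; methanol, CO
Why: Intramolecular alkoxycarbonylation (Semmelhack type), in which 5-exo anti-oxypalladation of the E-alkene by the tertiary alcohol, CO insertion with retention and methanolysis (CuCl2 reoxidises zerovalent palladium) add oxygen and CO2Me anti across C3=C4 to give the 3R,4S pair, while attack on the alkene face that keeps C4 and C14 pseudo-equatorial on the forming oxolane (no 1,3-clash with a C15 methyl, out,out-bridged ring 2) sets C3 cis to C1.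

Step 13
Reactants: 28 methyl (1R,4Z,8R,12S,13R)-8-{[(4-methoxybenzyl)oxy]methyl}-4,15,15-trimethyl-14-oxabicyclo[11.2.1]hexadec-4-ene-12-carboxylate
Product: 29 methyl (1R,4Z,8R,12S,13R)-8-(hydroxymethyl)-4,15,15-trimethyl-14-oxabicyclo[11.2.1]hexadec-4-ene-12-carboxylate
Conditions: DDQ, CH2Cl2/pH 7 buffer, 0 °C
Reagents that add atoms: none
Why: Oxidative PMB cleavage, in which DDQ oxidises the electron-rich benzylic ether to an oxocarbenium ion that water hydrolyses, leaving the trisubstituted alkene, the ether ring and the ester untouched.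

Step 14
Reactants: 29 methyl (1R,4Z,8R,12S,13R)-8-(hydroxymethyl)-4,15,15-trimethyl-14-oxabicyclo[11.2.1]hexadec-4-ene-12-carboxylate
Product: 31 (1R,4Z,8R,12S,13R)-12-(methoxycarbonyl)-4,15,15-trimethyl-14-oxabicyclo[11.2.1]hexadec-4-ene-8-carboxylic acid, via aldehyde 30 (not isolated)
Conditions: TEMPO (20 mol %), PhI(OAc)2 (2.5 equiv), MeCN/H2O, rt
Reagents that add atoms: water, O
Why: TEMPO/PhI(OAc)2 oxidation, in which the oxoammonium salt oxidises the primary alcohol to the aldehyde and, through its hydrate, to the acid without epimerising C8 or touching the alkene.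

Step 15
Reactants: 31 (1R,4Z,8R,12S,13R)-12-(methoxycarbonyl)-4,15,15-trimethyl-14-oxabicyclo[11.2.1]hexadec-4-ene-8-carboxylic acid
Product: 32 (1R,4Z,8R,12S,13R)-4,15,15-trimethyl-14-oxabicyclo[11.2.1]hexadec-4-ene-8,12-dicarboxylic acid
Conditions: Me3SnOH, ClCH2CH2Cl, 80 °C; then dilute aq. HCl
Reagents that add atoms: trimethyltin hydroxide, C[Sn](C)(C)O
Why: Trimethyltin hydroxide ester cleavage is a mild, nearly neutral hydrolysis of the methyl ester that avoids C4 epimerisation and retro-oxa-Michael opening of the β-alkoxy ester, delivering the diacid.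

**Compound list**
1 | (E)-1,4-dibromobut-2-ene | BrC/C=C/CBr | starting material
2 | 4-methoxybenzyl alcohol | COc1ccc(CO)cc1 | starting material
3 | (E)-1-bromo-4-[(4-methoxybenzyl)oxy]but-2-ene | COc1ccc(COC/C=C/CBr)cc1 | intermediate
4 | 2-(3-bromopropyl)-1,3-dioxolane | BrCCCC1OCCO1 | starting material
5 | [3-(1,3-dioxolan-2-yl)propyl]magnesium bromide | Br[Mg]CCCC1OCCO1 | intermediate
6 | 2-[(4R)-4-{[(4-methoxybenzyl)oxy]methyl}hex-5-en-1-yl]-1,3-dioxolane | C=C[C@H](COCc1ccc(OC)cc1)CCCC1OCCO1 | intermediate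
7 | (5R)-5-{[(4-methoxybenzyl)oxy]methyl}hept-6-enal | C=C[C@H](COCc1ccc(OC)cc1)CCCC=O | intermediate
8 | (3S,7R)-7-{[(4-methoxybenzyl)oxy]methyl}nona-1,8-dien-3-ol | C=C[C@H](COCc1ccc(OC)cc1)CCC[C@H](O)C=C | intermediate
9 | (4-bromobutoxy)(tert-butyl)dimethylsilane | CC(C)(C)[Si](C)(C)OCCCCBr | starting material
10 | propyne | CC#C | starting material
11 | {4-[(tert-butyldimethylsilyl)oxy]butyl}magnesium bromide | CC(C)(C)[Si](C)(C)OCCCC[Mg]Br | intermediate
12 | {4-[(tert-butyldimethylsilyl)oxy]butyl}copper | CC(C)(C)[Si](C)(C)OCCCC[Cu] | intermediate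
13 | {(1Z)-6-[(tert-butyldimethylsilyl)oxy]-2-methylhex-1-en-1-yl}copper | CC(C)(C)[Si](C)(C)OCCCC/C(C)=C\[Cu] | intermediate
14 | tert-butyl{[(5Z)-6-iodo-5-methylhex-5-en-1-yl]oxy}dimethylsilane | CC(C)(C)[Si](C)(C)OCCCC/C(C)=C\I | intermediate
15 | (5Z)-6-iodo-5-methylhex-5-en-1-ol | OCCCC/C(C)=C\I | intermediate
16 | (5Z)-6-iodo-5-methylhex-5-enal | O=CCCC/C(C)=C\I | intermediate
17 | (5Z)-6-iodo-5-methylhex-5-enoic acid | OC(=O)CCC/C(C)=C\I | intermediate
18 | O-acylisourea from 17 and N,N'-dicyclohexylcarbodiimide | O=C(CCC/C(C)=C\I)OC(=NC1CCCCC1)NC1CCCCC1 | intermediate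
19 | (3S,7R)-7-{[(4-methoxybenzyl)oxy]methyl}nona-1,8-dien-3-yl (5Z)-6-iodo-5-methylhex-5-enoate | C=C[C@H](COCc1ccc(OC)cc1)CCC[C@H](OC(=O)CCC/C(C)=C\I)C=C | intermediate
20 | trimethylsilyl ketene acetal of 19, C14 chain cis to the allylic oxygen | C=C[C@H](COCc1ccc(OC)cc1)CCC[C@H](O/C(O[Si](C)(C)C)=C\CC/C(C)=C\I)C=C | intermediate
21 | trimethylsilyl (2R,4E,9R)-2-[(3Z)-4-iodo-3-methylbut-3-en-1-yl]-9-{[(4-methoxybenzyl)oxy]methyl}undeca-4,10-dienoate | C[Si](C)(C)OC(=O)[C@H](CC/C(C)=C\I)C/C=C/CCC[C@@H](COCc1ccc(OC)cc1)C=C | intermediate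
22 | (2R,4E,9R)-2-[(3Z)-4-iodo-3-methylbut-3-en-1-yl]-9-{[(4-methoxybenzyl)oxy]methyl}undeca-4,10-dienoic acid | OC(=O)[C@H](CC/C(C)=C\I)C/C=C/CCC[C@@H](COCc1ccc(OC)cc1)C=C | intermediate
23 | methyl (2R,4E,9R)-2-[(3Z)-4-iodo-3-methylbut-3-en-1-yl]-9-{[(4-methoxybenzyl)oxy]methyl}undeca-4,10-dienoate | COC(=O)[C@H](CC/C(C)=C\I)C/C=C/CCC[C@@H](COCc1ccc(OC)cc1)C=C | intermediate
24 | methyl (2R,4E,9S)-11-(9-borabicyclo[3.3.1]nonan-9-yl)-2-[(3Z)-4-iodo-3-methylbut-3-en-1-yl]-9-{[(4-methoxybenzyl)oxy]methyl}undec-4-enoate | COC(=O)[C@H](CC/C(C)=C\I)C/C=C/CCC[C@@H](COCc1ccc(OC)cc1)CCB1C2CCCC1CCC2 | intermediate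
25 | methyl (1R,3E,8R,11Z)-8-{[(4-methoxybenzyl)oxy]methyl}-12-methylcyclotetradeca-3,11-diene-1-carboxylate | COC(=O)[C@H]1C/C=C/CCC[C@@H](COCc2ccc(OC)cc2)CC/C=C(/C)CC1 | intermediate
26 | 1-[(1R,3E,8R,11Z)-8-{[(4-methoxybenzyl)oxy]methyl}-12-methylcyclotetradeca-3,11-dien-1-yl]ethan-1-one | CC(=O)[C@H]1C/C=C/CCC[C@@H](COCc2ccc(OC)cc2)CC/C=C(/C)CC1 | intermediate
27 | 2-[(1R,3E,8R,11Z)-8-{[(4-methoxybenzyl)oxy]methyl}-12-methylcyclotetradeca-3,11-dien-1-yl]propan-2-ol | CC(C)(O)[C@H]1C/C=C/CCC[C@@H](COCc2ccc(OC)cc2)CC/C=C(/C)CC1 | intermediate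
28 | methyl (1R,4Z,8R,12S,13R)-8-{[(4-methoxybenzyl)oxy]methyl}-4,15,15-trimethyl-14-oxabicyclo[11.2.1]hexadec-4-ene-12-carboxylate | C/C1=C/CC[C@H](COCc3ccc(OC)cc3)CCC[C@H](C(=O)OC)[C@H]2C[C@@H](CC1)C(C)(C)O2 | intermediate
29 | methyl (1R,4Z,8R,12S,13R)-8-(hydroxymethyl)-4,15,15-trimethyl-14-oxabicyclo[11.2.1]hexadec-4-ene-12-carboxylate | C/C1=C/CC[C@H](CO)CCC[C@H](C(=O)OC)[C@H]2C[C@@H](CC1)C(C)(C)O2 | intermediate
30 | methyl (1R,4Z,8R,12S,13R)-8-formyl-4,15,15-trimethyl-14-oxabicyclo[11.2.1]hexadec-4-ene-12-carboxylate | C/C1=C/CC[C@H](C=O)CCC[C@H](C(=O)OC)[C@H]2C[C@@H](CC1)C(C)(C)O2 | intermediate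
31 | (1R,4Z,8R,12S,13R)-12-(methoxycarbonyl)-4,15,15-trimethyl-14-oxabicyclo[11.2.1]hexadec-4-ene-8-carboxylic acid | C/C1=C/CC[C@H](C(=O)O)CCC[C@H](C(=O)OC)[C@H]2C[C@@H](CC1)C(C)(C)O2 | intermediate
32 | (1R,4Z,8R,12S,13R)-4,15,15-trimethyl-14-oxabicyclo[11.2.1]hexadec-4-ene-8,12-dicarboxylic acid (CNP0115244.2) | C/C1=C/CC[C@H](C(=O)O)CCC[C@H](C(=O)O)[C@H]2C[C@@H](CC1)C(C)(C)O2 | target

**Step count and risk**
Total step count: 15. Longest linear sequence: 13 steps (steps 1–4 and 7–15); the iodo acid branch (steps 5–6) joins at step 7.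

Most likely to fail, in order:

Step 12 (alkoxycarbonylation). The risks are the face selectivity at C3 (cis versus trans bridging), β-hydride elimination from the secondary alkylpalladium, and low reactivity of the internal alkene. The fallback sets out from 27 and comes back at 28. Treat 27 with Hg(OCOCF3)2 in CH2Cl2; this anti-oxymercuration is reversible, so it can equilibrate to the less strained cis-bridged ether. Brine exchange then gives the isolable chloro[(1R,4Z,8R,12S,13R)-8-{[(4-methoxybenzyl)oxy]methyl}-4,15,15-trimethyl-14-oxabicyclo[11.2.1]hexadec-4-en-12-yl]mercury F1, whose diastereomers can be separated. Transmetalation to divalent palladium and carbonylation with retention at carbon (Li2PdCl4, CO, MeOH) returns 28.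

Step 10 (Suzuki macrocyclisation). The risks are oligomerisation, protodeboronation and a competing intramolecular Heck reaction. The fallback sets out from 17 and 6 and comes back at 25; it couples first and closes the ring as a lactone, which is then rearranged transannularly (an untested ring-size-neutral variant of the lactone Ireland–Claisen).
- MeI/K2CO3 converts 17 into methyl (5Z)-6-iodo-5-methylhex-5-enoate F2.
- 9-BBN converts 6 into the B-alkyl-9-BBN adduct of 6 F3, which couples with F2 (Pd(dppf)Cl2, AsPh3, Cs2CO3) to methyl (5Z,9R)-12-(1,3-dioxolan-2-yl)-9-{[(4-methoxybenzyl)oxy]methyl}-5-methyldodec-5-enoate F4.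
- Dilute aqueous HCl gives methyl (5Z,9R)-9-{[(4-methoxybenzyl)oxy]methyl}-5-methyl-13-oxotridec-5-enoate F5.
- Zn(CH=CH2)2 with (+)-MIB gives methyl (5Z,9R,13S)-13-hydroxy-9-{[(4-methoxybenzyl)oxy]methyl}-5-methylpentadeca-5,14-dienoate F6.
- LiOH gives (5Z,9R,13S)-13-hydroxy-9-{[(4-methoxybenzyl)oxy]methyl}-5-methylpentadeca-5,14-dienoic acid F7.
- 2,4,6-Trichlorobenzoyl chloride/Et3N gives the mixed 2,4,6-trichlorobenzoic anhydride of F7 F8, which closes under DMAP at high dilution to (6Z,10R,14S)-14-ethenyl-10-{[(4-methoxybenzyl)oxy]methyl}-6-methyl-1-oxacyclotetradec-6-en-2-one F9.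
- LiN(i-Pr)2/Me3SiCl gives the trimethylsilyl ketene acetal of F9 F10. Its transannular Ireland–Claisen rearrangement (same chair as in step 8) gives trimethylsilyl (1R,3E,8R,11Z)-8-{[(4-methoxybenzyl)oxy]methyl}-12-methylcyclotetradeca-3,11-diene-1-carboxylate F11.
- Aqueous work-up gives (1R,3E,8R,11Z)-8-{[(4-methoxybenzyl)oxy]methyl}-12-methylcyclotetradeca-3,11-diene-1-carboxylic acid F12, and MeI/K2CO3 then gives 25.

Step 4 (asymmetric vinylation). The risk is modest enantioselectivity with an unbranched, functionalised aldehyde. The fallback sets out from 7 and comes back at 8, replacing the addition by an asymmetric ketone reduction.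
- LiC≡CSiMe3 in THF at −78 °C gives (7R)-7-{[(4-methoxybenzyl)oxy]methyl}-1-(trimethylsilyl)non-8-en-1-yn-3-ol as both C3 epimers F13.
- Dess–Martin periodinane gives (7R)-7-{[(4-methoxybenzyl)oxy]methyl}-1-(trimethylsilyl)non-8-en-1-yn-3-one F14.
- Transfer hydrogenation with RuCl(TsDPEN)(p-cymene) (enantiomer chosen for the 3S alcohol) in i-PrOH gives (3S,7R)-7-{[(4-methoxybenzyl)oxy]methyl}-1-(trimethylsilyl)non-8-en-1-yn-3-ol F15.
- K2CO3/MeOH gives (3S,7R)-7-{[(4-methoxybenzyl)oxy]methyl}non-8-en-1-yn-3-ol F16.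
- Semi-hydrogenation over Pd/CaCO3 poisoned with Pb(OAc)2 and quinoline returns 8.

Further compounds
F1 | step 12 | chloro[(1R,4Z,8R,12S,13R)-8-{[(4-methoxybenzyl)oxy]methyl}-4,15,15-trimethyl-14-oxabicyclo[11.2.1]hexadec-4-en-12-yl]mercury | C/C1=C/CC[C@H](COCc3ccc(OC)cc3)CCC[C@H]([Hg]Cl)[C@H]2C[C@@H](CC1)C(C)(C)O2
F2 | step 10 | methyl (5Z)-6-iodo-5-methylhex-5-enoate | COC(=O)CCC/C(C)=C\I
F3 | step 10 | B-alkyl-9-BBN adduct of 6, 9-[(3S)-6-(1,3-dioxolan-2-yl)-3-{[(4-methoxybenzyl)oxy]methyl}hexyl]-9-borabicyclo[3.3.1]nonane | O1CCOC1CCC[C@@H](COCc1ccc(OC)cc1)CCB1C2CCCC1CCC2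
F4 | step 10 | methyl (5Z,9R)-12-(1,3-dioxolan-2-yl)-9-{[(4-methoxybenzyl)oxy]methyl}-5-methyldodec-5-enoate | COC(=O)CCC/C(C)=C\CC[C@H](COCc1ccc(OC)cc1)CCCC1OCCO1
F5 | step 10 | methyl (5Z,9R)-9-{[(4-methoxybenzyl)oxy]methyl}-5-methyl-13-oxotridec-5-enoate | COC(=O)CCC/C(C)=C\CC[C@H](COCc1ccc(OC)cc1)CCCC=O
F6 | step 10 | methyl (5Z,9R,13S)-13-hydroxy-9-{[(4-methoxybenzyl)oxy]methyl}-5-methylpentadeca-5,14-dienoate | COC(=O)CCC/C(C)=C\CC[C@H](COCc1ccc(OC)cc1)CCC[C@H](O)C=C
F7 | step 10 | (5Z,9R,13S)-13-hydroxy-9-{[(4-methoxybenzyl)oxy]methyl}-5-methylpentadeca-5,14-dienoic acid | OC(=O)CCC/C(C)=C\CC[C@H](COCc1ccc(OC)cc1)CCC[C@H](O)C=C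
F8 | step 10 | mixed 2,4,6-trichlorobenzoic anhydride of F7 | O=C(OC(=O)CCC/C(C)=C\CC[C@H](COCc1ccc(OC)cc1)CCC[C@H](O)C=C)c1c(Cl)cc(Cl)cc1Cl
F9 | step 10 | (6Z,10R,14S)-14-ethenyl-10-{[(4-methoxybenzyl)oxy]methyl}-6-methyl-1-oxacyclotetradec-6-en-2-one | O=C1CCC/C(C)=C\CC[C@H](COCc2ccc(OC)cc2)CCC[C@@H](C=C)O1
F10 | step 10 | trimethylsilyl ketene acetal of F9 | C[Si](C)(C)O/C1=C/CC/C(C)=C\CC[C@H](COCc2ccc(OC)cc2)CCC[C@@H](C=C)O1
F11 | step 10 | trimethylsilyl (1R,3E,8R,11Z)-8-{[(4-methoxybenzyl)oxy]methyl}-12-methylcyclotetradeca-3,11-diene-1-carboxylate | C[Si](C)(C)OC(=O)[C@H]1C/C=C/CCC[C@@H](COCc2ccc(OC)cc2)CC/C=C(/C)CC1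
F12 | step 10 | (1R,3E,8R,11Z)-8-{[(4-methoxybenzyl)oxy]methyl}-12-methylcyclotetradeca-3,11-diene-1-carboxylic acid | OC(=O)[C@H]1C/C=C/CCC[C@@H](COCc2ccc(OC)cc2)CC/C=C(/C)CC1
F13 | step 4 | (7R)-7-{[(4-methoxybenzyl)oxy]methyl}-1-(trimethylsilyl)non-8-en-1-yn-3-ol as both C3 epimers | C=C[C@H](COCc1ccc(OC)cc1)CCCC(O)C#C[Si](C)(C)C
F14 | step 4 | (7R)-7-{[(4-methoxybenzyl)oxy]methyl}-1-(trimethylsilyl)non-8-en-1-yn-3-one | C=C[C@H](COCc1ccc(OC)cc1)CCCC(=O)C#C[Si](C)(C)C
F15 | step 4 | (3S,7R)-7-{[(4-methoxybenzyl)oxy]methyl}-1-(trimethylsilyl)non-8-en-1-yn-3-ol | C=C[C@H](COCc1ccc(OC)cc1)CCC[C@H](O)C#C[Si](C)(C)C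
F16 | step 4 | (3S,7R)-7-{[(4-methoxybenzyl)oxy]methyl}non-8-en-1-yn-3-ol | C=C[C@H](COCc1ccc(OC)cc1)CCC[C@H](O)C#C
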